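**Structural features**

The target (37 below) is a C20 cembranoid: a 14-membered carbocycle (ring A, C1–C14) cis-fused at C1–C2 to an α-methylene-γ-butyrolactone (ring B: O, C2, C1, C15, C16, with exocyclic C15=C17H2). Cembrane numbering is used for atoms throughout: C1 carries C15, C2 carries the lactone oxygen, then C3=C4(C18H3), C5, C6, C7=C8(C19H2OAc), C9, C10, C11=C12(C20H3), C13, C14. Ring A holds three trisubstituted olefins, each with its two ring bonds trans (3E, 11E, and 7Z only because the acetoxymethyl group outranks C9), separated by CH2–CH2 units. The only stereocentres are the contiguous C1 and C2 (1S,2S; H1 and H2 cis), and there is no third centre to relay them, so their absolute sense must come from a reagent. C2 is both allylic and acyloxy-substituted, so the C2–O bond ionises easily; the α-methylene lactone is a Michael acceptor; the C19 allylic acetate will not survive hydrides or organolithiums. The oxidised C19 methyl rules out a farnesyl or geranylgeranyl starting chain. The real difficulty is to close ring A and set the cis C1/C2 dyad in one absolute sense. The array O–C2–C1–C15(=C17H2) is the retron of a [2,3]-Wittig rearrangement, and the neighbouring C3=C4 olefin can be carried as an alkyne that makes C2–H acidic: this is the feature the key step exploits.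

**Logic of the disconnections**

37 ⇒ 36 ⇒ 35. The O–acetyl bond at C19 is cut, and the C19 oxygen is traced to its 4-methoxybenzyl ether. Reason: an allylic acetate cannot pass the hydride, organolithium and amide-base steps, an ether can. Gain: none in the skeleton, but C19–O is inert until the end. Demand: oxidative ether cleavage and acylation must spare the α-methylene lactone and the ionisable C2–O bond.

35 ⇒ 32 ⇒ 31. The O(C2)–C16 acyl bond is cut and C16 is lowered to the alcohol level (diol 32, then its C16 silyl ether 31). Reason: ring B is electrophilic and would not survive the steps that build the C3=C4 olefin. Gain: ring B disappears and C16 is a protected CH2OH. Demand: the oxidation must take the primary allylic C16–OH before the secondary allylic C2–OH.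

31 ⇒ 30 ⇒ 28. The C4–C18 bond is cut (vinyl iodide 30), then C3–H and C4–I are removed to return the C3≡C4 alkyne 28. Reason: the alkyne is what makes C2–H acidic in the key step, and a C2 alkoxide directs trans-hydroalumination. Gain: one stereodefined trisubstituted olefin becomes a triple bond. Demand: aluminium on C4, trans addition, retention in the iodinolysis and in the coupling.

28 ⇒ 26 (key). The C1–C2 bond is cut, O(C2) is reconnected to C17 and the double bond moves from C15=C17 back to C1=C15. Reason: this is the one bond whose formation creates both stereocentres at once through a cyclic transition state. Gain: both stereocentres and the carbocycle vanish; 26 is an achiral 17-membered ether closed by a C–O bond. Demand: deprotonation at C2 only, [2,3] and not [1,2] shift, C14 cis to C17 on C1=C15, and a chiral base that tells the two C2 protons apart.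

26 ⇒ 25 ⇒ 24. The O–C17 bond is cut (alkoxide on the C2 oxygen, allylic bromide at C17), then the C2 hydroxyl is traced to its silyl ether. Reason: C–O bond formation is the easiest way to close a large ring. Gain: an open chain. Demand: SN2 and not SN2' attack, ring closure faster than oligomerisation, a C2 protecting group that leaves before the C16 one.

24 ⇒ 23 ⇒ 22 ⇒ 21 ⇒ 19 + 20. C16 is returned to the ester level, the C17 bromide is transposed to a C1 hydroxyl, and the C1–C15 bond is cut. Reason: the C1=C15 olefin with two different CH2X arms and fixed geometry is the product of an allylic transposition of a hydroxy acrylate. Gain: C15, C16 and C17 come from 20 in one step. Demand: bromide must enter with the ester trans to C14, and hydride must reduce the ester without touching the bromide.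

19 ⇒ 18 ⇒ 16 ⇒ 14 + 15 (+ 11). The C13–C14 bond is cut as a [3,3] shift (C14 and C1 from 11) and the C11–C12 bond as a carbonyl addition of 15. Reason: the chair Claisen transition state delivers the 11E olefin. Gain: a shorter aldehyde. Demand: high E selectivity.

14 ⇒ 13 ⇒ 10 ⇒ 5 + 8 (+ 11). The C9–C10 bond is cut as a [3,3] shift and the C7–C8 bond as addition of the vinyl-lithium from 8. Reason: the C7=C8 olefin is made with the C19 oxygen already in place and with C6 trans to C9. Gain: two small fragments. Demand: the lithio reagent must add before it eliminates.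

5 ⇒ 4 ⇒ 1 + 2 and 8 ⇒ 6 + 7. The C4–C5 bond is cut (acetylide opening of 2) and the O–C19 bond of 8 (alkoxide of 7 on 6). All six are commercial.

**Other disconnections considered**

Alternative 1: Cut C1–C2 and O–C16 together. The seco aldehyde A1 (enal at C2, (Z)-2-(bromomethyl)enoate at C15–C17) would be closed by an intramolecular carbonyl allylation with CrCl2 (divalent chromium) or zinc, the alkoxide lactonising to 37. This is the first route to come to mind and the shortest on paper. The allyl metal from A1 equilibrates by 1,3-metal shift, so the C1=C15 geometry does not map onto the C1/C2 relationship. Cis versus trans would depend on an open or closed macrocyclic transition state. The absolute sense would need a chiral ligand on the metal in an end-to-end cyclisation at high dilution, and the enal is ambident. The chosen step makes the same bond through a concerted transition state that does translate geometry into configuration, and as a ring contraction.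

Alternative 2: Cut C1–C14. The N-acyloxyphthalimide A2 would be reduced at a cathode; loss of CO2 gives the primary C14 radical, which adds to C1 of the butenolide, and β-scission of the C17–S bond unveils C15=C17 and gives 37 as the last step. The step economy after the key step is the best of all plans. C1, however, would be set only by face selectivity next to an existing C2, with no cyclic link between the two centres. In the intermolecular series, attack anti to the C2 substituent is preferred, which is the trans lactone, and a ten-atom tether can reach either face. The C2–H of A2 is vinylogously acidic and doubly allylic, a racemisation risk during its preparation. Addition–fragmentation at the substituted terminus of such an allyl sulfone, as a macrocyclisation, is untested.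

Alternative 3: Cut C1–C14 by a [3,3] shift. The 18-membered macrolactone A3 (the C17 hydroxymethyl group of the butenolide esterified by a seco acid with one extra carboxyl carbon on C14) would undergo Ireland–Claisen ring contraction to A4, the 14-carboxy derivative of 37, and radical decarboxylation would give 37. Macrolactonisation is reliable, but the amide base and silyl chloride needed for enolisation would first remove the acidic C2–H of the butenolide and erase C2. C1 again rests on face selectivity with a chair/boat ambiguity. One carbon is installed and removed in two extra steps, the second a radical reaction in the presence of the α-methylene lactone.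

Key step: step 16

Remarks: PMB = 4-methoxybenzyl, TBS = tert-butyldimethylsilyl, TIPS = triisopropylsilyl. The two antipodes of the amine of step 16 are equally available; the one whose amide furnishes the (1R,14S) alcohol 28 is used.

**Steps**

Step 1
Reactants: 1 tert-butyldimethyl(prop-2-yn-1-yloxy)silane; 2 oxetane
Product: 4 6-(TBS-oxy)hex-4-yn-1-ol, via lithium acetylide 3 (not isolated)
Conditions: n-BuLi, THF, −78 °C; BF3·OEt2, then 2, −78 °C
Reagents that add atoms: none
Why: Deprotonation of the terminal alkyne (the only acidic C–H at −78 °C) gives 3, which opens BF3-activated oxetane by SN2 attack at carbon; this fixes C2 to C7 with the C2 oxygen already protected.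

Step 2
Reactants: 4 6-(TBS-oxy)hex-4-yn-1-ol
Product: 5 6-(TBS-oxy)hex-4-ynal
Conditions: TEMPO (10 mol %), PhI(OAc)2 (1.1 equiv), DCM, rt
Reagents that add atoms: none
Why: Oxoammonium (TEMPO) oxidation of a primary alcohol stops at the aldehyde; the silyl ether and the alkyne are inert and nothing present can move the triple bond.

Step 3
Reactants: 6 2,3-dibromoprop-1-ene; 7 4-methoxybenzyl alcohol
Product: 8 1-{[(2-bromoprop-2-en-1-yl)oxy]methyl}-4-methoxybenzene
Conditions: 7, NaH, THF, 0 °C; then 6, 0 °C → rt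
Reagents that add atoms: none
Why: Williamson etherification; the alkoxide of 7 displaces the allylic bromide of 6 by SN2 and the vinylic bromide is inert to alkoxide.

Step 4
Reactants: 8 1-{[(2-bromoprop-2-en-1-yl)oxy]methyl}-4-methoxybenzene; 5 6-(TBS-oxy)hex-4-ynal
Product: 10 rac-8-(TBS-oxy)-2-[(PMB-oxy)methyl]oct-1-en-6-yn-3-ol, via vinyllithium 9 (not isolated)
Conditions: 8, t-BuLi (2 equiv), Et2O, −78 °C; then 5, −78 °C
Reagents that add atoms: none
Why: Bromine–lithium exchange gives 9, which adds 1,2 to the aldehyde at −78 °C before β-elimination to allene can compete; the new carbinol centre is racemic and is erased in step 5.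

Step 5
Reactants: 10 rac-8-(TBS-oxy)-2-[(PMB-oxy)methyl]oct-1-en-6-yn-3-ol; 11 triethyl orthoacetate
Product: 13 ethyl (4Z)-10-(TBS-oxy)-4-[(PMB-oxy)methyl]dec-4-en-8-ynoate, via ketene acetal 12 (not isolated)
Conditions: 11 (6 equiv), EtCO2H (cat.), 140 °C, EtOH distilled off
Reagents that add atoms: none
Why: Johnson–Claisen rearrangement; in the chair transition state of 12 the C6 chain is pseudo-equatorial (axial it would clash with the ethoxy group), so C6 ends trans to the new C9–C10 bond and cis to C19, the geometry of the target's C7=C8 olefin.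

Step 6
Reactants: 13 ethyl (4Z)-10-(TBS-oxy)-4-[(PMB-oxy)methyl]dec-4-en-8-ynoate
Product: 14 (4Z)-10-(TBS-oxy)-4-[(PMB-oxy)methyl]dec-4-en-8-ynal
Conditions: i-Bu2AlH (1.05 equiv), DCM, −78 °C
Reagents that add atoms: none
Why: Partial ester reduction; at −78 °C the aluminium hemiacetal persists until work-up, so the saturated ester stops at the aldehyde while ethers, alkyne and olefin are inert.

Step 7
Reactants: 14 (4Z)-10-(TBS-oxy)-4-[(PMB-oxy)methyl]dec-4-en-8-ynal; 15 isopropenylmagnesium bromide
Product: 16 rac-(6Z)-12-(TBS-oxy)-2-methyl-6-[(PMB-oxy)methyl]dodeca-1,6-dien-10-yn-3-ol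
Conditions: THF, −78 → 0 °C
Reagents that add atoms: none
Why: Grignard 1,2-addition installs C12, C13 and C20; the racemic carbinol centre is consumed in step 8.

Step 8
Reactants: 16 rac-(6Z)-12-(TBS-oxy)-2-methyl-6-[(PMB-oxy)methyl]dodeca-1,6-dien-10-yn-3-ol; 11 triethyl orthoacetate
Product: 18 ethyl (4E,8Z)-14-(TBS-oxy)-4-methyl-8-[(PMB-oxy)methyl]tetradeca-4,8-dien-12-ynoate, via ketene acetal 17 (not isolated)
Conditions: 11 (6 equiv), EtCO2H (cat.), 140 °C, EtOH distilled off
Reagents that add atoms: none
Why: Second Johnson–Claisen rearrangement; the chair transition state of 17 with the C10 chain pseudo-equatorial gives the 11E olefin and brings in C14 and C1 (as the ester carbon).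

Step 9
Reactants: 18 ethyl (4E,8Z)-14-(TBS-oxy)-4-methyl-8-[(PMB-oxy)methyl]tetradeca-4,8-dien-12-ynoate
Product: 19 (4E,8Z)-14-(TBS-oxy)-4-methyl-8-[(PMB-oxy)methyl]tetradeca-4,8-dien-12-ynal
Conditions: i-Bu2AlH (1.05 equiv), DCM, −78 °C
Reagents that add atoms: none
Why: Partial ester reduction as in step 6; the product is the C1 aldehyde.

Step 10
Reactants: 19 (4E,8Z)-14-(TBS-oxy)-4-methyl-8-[(PMB-oxy)methyl]tetradeca-4,8-dien-12-ynal; 20 methyl acrylate
Product: 21 rac-methyl (6E,10Z)-16-(TBS-oxy)-3-hydroxy-6-methyl-2-methylidene-10-[(PMB-oxy)methyl]hexadeca-6,10-dien-14-ynoate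
Conditions: DABCO (1 equiv), 20 (5 equiv), MeOH, rt
Reagents that add atoms: none
Why: Morita–Baylis–Hillman reaction; the amine–acrylate zwitterion adds to the aldehyde and the amine is expelled, joining C1 to C15 and bringing in C16 and C17; the racemic C1 carbinol is removed in step 11.

Step 11
Reactants: 21 rac-methyl (6E,10Z)-16-(TBS-oxy)-3-hydroxy-6-methyl-2-methylidene-10-[(PMB-oxy)methyl]hexadeca-6,10-dien-14-ynoate
Product: 22 methyl (2Z,6E,10Z)-2-(bromomethyl)-16-(TBS-oxy)-6-methyl-10-[(PMB-oxy)methyl]hexadeca-2,6,10-trien-14-ynoate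
Conditions: NBS, Me2S, DCM, 0 °C → rt
Reagents that add atoms: N-bromosuccinimide, O=C1CCC(=O)N1Br
Why: The bromosulfonium salt from NBS and Me2S activates the allylic alcohol and bromide enters at C17 with allylic transposition (Corey–Kim type); for hydroxy acrylates of this kind the ester is expected trans to the alkyl chain, so C17 (CH2Br) is cis to C14, the geometry the key step needs.

Step 12
Reactants: 22 methyl (2Z,6E,10Z)-2-(bromomethyl)-16-(TBS-oxy)-6-methyl-10-[(PMB-oxy)methyl]hexadeca-2,6,10-trien-14-ynoate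
Product: 23 (2Z,6E,10Z)-2-(bromomethyl)-16-(TBS-oxy)-6-methyl-10-[(PMB-oxy)methyl]hexadeca-2,6,10-trien-14-yn-1-ol
Conditions: i-Bu2AlH (2.2 equiv), DCM, −78 °C
Reagents that add atoms: none
Why: At −78 °C the hydride reduces the conjugated ester to the allylic alcohol faster than it attacks the allylic bromide, a known behaviour of 2-(bromomethyl)acrylates; the olefin geometry is untouched.

Step 13
Reactants: 23 (2Z,6E,10Z)-2-(bromomethyl)-16-(TBS-oxy)-6-methyl-10-[(PMB-oxy)methyl]hexadeca-2,6,10-trien-14-yn-1-ol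
Product: 24 tert-butyl{[(6Z,10E,14Z)-16-bromo-11-methyl-7-[(PMB-oxy)methyl]-15-[(TIPS-oxy)methyl]hexadeca-6,10,14-trien-2-yn-1-yl]oxy}dimethylsilane
Conditions: TIPSOTf, 2,6-lutidine, DCM, −78 °C
Reagents that add atoms: triisopropylsilyl trifluoromethanesulfonate, CC(C)[Si](OS(=O)(=O)C(F)(F)F)(C(C)C)C(C)C
Why: Silylation with the triflate and a hindered pyridine base is fast at −78 °C and offers no nucleophile that could displace the allylic bromide.

Step 14
Reactants: 24 tert-butyl{[(6Z,10E,14Z)-16-bromo-11-methyl-7-[(PMB-oxy)methyl]-15-[(TIPS-oxy)methyl]hexadeca-6,10,14-trien-2-yn-1-yl]oxy}dimethylsilane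
Product: 25 (6Z,10E,14Z)-16-bromo-11-methyl-7-[(PMB-oxy)methyl]-15-[(TIPS-oxy)methyl]hexadeca-6,10,14-trien-2-yn-1-ol
Conditions: HF (48% aq.), MeCN, 0 °C
Reagents that add atoms: none
Why: Acidic fluoride cleaves the primary TBS ether much faster than the bulkier TIPS ether, and no base or good nucleophile is present to attack the allylic bromide.

Step 15
Reactants: 25 (6Z,10E,14Z)-16-bromo-11-methyl-7-[(PMB-oxy)methyl]-15-[(TIPS-oxy)methyl]hexadeca-6,10,14-trien-2-yn-1-ol
Product: 26 (3E,7E,11Z)-11-[(PMB-oxy)methyl]-7-methyl-3-[(TIPS-oxy)methyl]-1-oxacycloheptadeca-3,7,11-trien-15-yne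
Conditions: NaH (3 equiv), THF, 50 °C, slow addition of 25 (final 2 mM)
Reagents that add atoms: none
Why: Intramolecular Williamson etherification; the propargylic alkoxide displaces the primary allylic bromide by SN2 (SN2' attack at the secondary C1 is hindered), and slow addition keeps the open-chain alkoxide dilute enough for the 17-membered ring to win over oligomers.

Step 16
Reactants: 26 (3E,7E,11Z)-11-[(PMB-oxy)methyl]-7-methyl-3-[(TIPS-oxy)methyl]-1-oxacycloheptadeca-3,7,11-trien-15-yne
Product: 28 (1R,6Z,10E,14S)-7-[(PMB-oxy)methyl]-11-methyl-14-[3-(TIPS-oxy)prop-1-en-2-yl]cyclotetradeca-6,10-dien-2-yn-1-ol, via lithiated ether 27 (not isolated)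
Conditions: C2-symmetric bis(1-phenylethyl)amine (1.5 equiv; the antipode that gives the (1R,14S) product), n-BuLi (1.4 equiv), THF, −40 → −15 °C; aq. NH4Cl
Reagents that add atoms: none
Why: The lithium amide removes a proton from C2, the most acidic C–H of 26 (α to oxygen and propargylic), to give 27. The carbanion then attacks C1 across the ether bridge through a five-membered, six-electron transition state while the O–C17 bond breaks and the double bond moves from C1=C15 to C15=C17; this is a [2,3]-Wittig rearrangement, and its closest precedent is the amide-base ring contraction of large-ring propargyl allyl ethers to propargylic carbinols. Ring A is closed here as a 17 → 14 ring contraction (O, C17 and C15 leave the ring), not as an end-to-end cyclisation, so the entropic cost was paid in the easier C–O closure of step 15. C1 and C2 are created together and their relative configuration is fixed by the envelope transition state: the alkynyl group on C2 sits exo, away from the CH2OTIPS group on C15, and because C14 is cis to C17 it lies on the same side as the exo alkynyl group, so C3 and C14 become syn across the new bond (the Z-allyl-to-syn rule), which is the cis relationship of ring B. The ten-atom tether C4–C13 that joins C3 to C14 spans this same-side arrangement most easily, so the ring reinforces the acyclic preference. The absolute sense is set by the chiral amide, which tells the two enantiotopic C2 protons apart inside its lithium aggregate, the propargyllithium rearranging faster than it racemises at this temperature. Three selectivities are needed: C2–H over C17–H deprotonation and [2,3] over [1,2] shift, both secured by the substrate and the low temperature, and one enantiotopic proton over the other, secured only by the reagent and therefore the least certain.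

Step 17
Reactants: 28 (1R,6Z,10E,14S)-7-[(PMB-oxy)methyl]-11-methyl-14-[3-(TIPS-oxy)prop-1-en-2-yl]cyclotetradeca-6,10-dien-2-yn-1-ol
Product: 30 (1R,2Z,6Z,10E,14S)-3-iodo-7-[(PMB-oxy)methyl]-11-methyl-14-[3-(TIPS-oxy)prop-1-en-2-yl]cyclotetradeca-2,6,10-trien-1-ol, via alkenylaluminate 29 (not isolated)
Conditions: NaAlH2(OCH2CH2OMe)2, THF, 0 °C → rt; then iodine, THF, −78 → 0 °C
Reagents that add atoms: iodine, [I][I]
Why: The C2 alkoxide binds aluminium and hydride is delivered intramolecularly to C3 with aluminium on C4 (trans-hydroalumination through oxa-aluminacycle 29); iodine cleaves the C4–Al bond with retention, so iodine is cis to C2 and C5 is trans to C2.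

Step 18
Reactants: 30 (1R,2Z,6Z,10E,14S)-3-iodo-7-[(PMB-oxy)methyl]-11-methyl-14-[3-(TIPS-oxy)prop-1-en-2-yl]cyclotetradeca-2,6,10-trien-1-ol
Product: 31 (1S,2E,6Z,10E,14S)-7-[(PMB-oxy)methyl]-3,11-dimethyl-14-[3-(TIPS-oxy)prop-1-en-2-yl]cyclotetradeca-2,6,10-trien-1-ol
Conditions: MeZnCl (3 equiv), Pd(PPh3)4 (zerovalent palladium, 5 mol %), THF, rt → 45 °C
Reagents that add atoms: methylzinc chloride, C[Zn]Cl
Why: Negishi coupling; oxidative addition, transmetallation and reductive elimination all retain the olefin geometry, so C18 is cis to C2 and the 3E olefin results (the descriptor at the carbinol changes from R to S only because the priorities change).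

Step 19
Reactants: 31 (1S,2E,6Z,10E,14S)-7-[(PMB-oxy)methyl]-3,11-dimethyl-14-[3-(TIPS-oxy)prop-1-en-2-yl]cyclotetradeca-2,6,10-trien-1-ol
Product: 32 (1S,2E,6Z,10E,14S)-14-(3-hydroxyprop-1-en-2-yl)-7-[(PMB-oxy)methyl]-3,11-dimethylcyclotetradeca-2,6,10-trien-1-ol
Conditions: TBAF, THF, 0 °C → rt
Reagents that add atoms: none
Why: Fluoride cleaves the silyl ether; the PMB ether, the olefins and both stereocentres are untouched.

Step 20
Reactants: 32 (1S,2E,6Z,10E,14S)-14-(3-hydroxyprop-1-en-2-yl)-7-[(PMB-oxy)methyl]-3,11-dimethylcyclotetradeca-2,6,10-trien-1-ol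
Product: 35 (1S,2S,3E,7Z,11E)-19-[(4-methoxybenzyl)oxy]cembra-3,7,11,15(17)-tetraen-16,2-olide, via hydroxy enal 33 (not isolated), via lactol 34 (not isolated)
Conditions: TEMPO (20 mol %), PhI(OAc)2 (2.5 equiv), DCM, rt
Reagents that add atoms: none
Why: The oxoammonium salt oxidises the unhindered primary allylic alcohol first to enal 33, which the cis-disposed C2 hydroxyl traps as lactol 34; a second oxidation gives the lactone (oxidative lactonisation of a 1,4-diol), which also takes the secondary C2–OH out of competition; C1 and C2 are not touched.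

Step 21
Reactants: 35 (1S,2S,3E,7Z,11E)-19-[(4-methoxybenzyl)oxy]cembra-3,7,11,15(17)-tetraen-16,2-olide
Product: 36 (1S,2S,3E,7Z,11E)-19-hydroxycembra-3,7,11,15(17)-tetraen-16,2-olide
Conditions: DDQ, DCM–pH 7 phosphate buffer (10:1), 0 °C
Reagents that add atoms: none
Why: Oxidative cleavage of the electron-rich benzyl ether by hydride abstraction and hydrolysis of the oxocarbenium ion; the neutral buffered medium spares the α-methylene lactone and the ionisable C2–O bond.

Step 22
Reactants: 36 (1S,2S,3E,7Z,11E)-19-hydroxycembra-3,7,11,15(17)-tetraen-16,2-olide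
Product: 37 (1S,2S,3E,7Z,11E)-19-acetoxycembra-3,7,11,15(17)-tetraen-16,2-olide, the target
Conditions: Ac2O, pyridine, DMAP (cat.), DCM, 0 °C
Reagents that add atoms: acetic anhydride, CC(=O)OC(C)=O
Why: Acylation of the primary allylic alcohol under mildly basic conditions that neither add to nor isomerise the α-methylene lactone.

**Compound list**

1 | tert-butyldimethyl(prop-2-yn-1-yloxy)silane | C#CCO[Si](C)(C)C(C)(C)C | starting material
2 | oxetane | C1COC1 | starting material
3 | {3-[(tert-butyldimethylsilyl)oxy]prop-1-yn-1-yl}lithium | [Li]C#CCO[Si](C)(C)C(C)(C)C | intermediate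
4 | 6-(TBS-oxy)hex-4-yn-1-ol | OCCCC#CCO[Si](C)(C)C(C)(C)C | intermediate
5 | 6-(TBS-oxy)hex-4-ynal | O=CCCC#CCO[Si](C)(C)C(C)(C)C | intermediate
6 | 2,3-dibromoprop-1-ene | C=C(Br)CBr | starting material
7 | 4-methoxybenzyl alcohol | COc1ccc(CO)cc1 | starting material
8 | 1-{[(2-bromoprop-2-en-1-yl)oxy]methyl}-4-methoxybenzene | C=C(Br)COCc1ccc(OC)cc1 | intermediate
9 | {3-[(4-methoxybenzyl)oxy]prop-1-en-2-yl}lithium | [Li]C(=C)COCc1ccc(OC)cc1 | intermediate
10 | rac-8-(TBS-oxy)-2-[(PMB-oxy)methyl]oct-1-en-6-yn-3-ol | C=C(COCc1ccc(OC)cc1)C(O)CCC#CCO[Si](C)(C)C(C)(C)C | intermediate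
11 | triethyl orthoacetate | CCOC(C)(OCC)OCC | starting material
12 | 1-ethoxyvinyl ether of 10 (mixed ketene acetal) | C=C(OCC)OC(CCC#CCO[Si](C)(C)C(C)(C)C)C(=C)COCc1ccc(OC)cc1 | intermediate
13 | ethyl (4Z)-10-(TBS-oxy)-4-[(PMB-oxy)methyl]dec-4-en-8-ynoate | CCOC(=O)CC/C(COCc1ccc(OC)cc1)=C/CCC#CCO[Si](C)(C)C(C)(C)C | intermediate
14 | (4Z)-10-(TBS-oxy)-4-[(PMB-oxy)methyl]dec-4-en-8-ynal | O=CCC/C(COCc1ccc(OC)cc1)=C/CCC#CCO[Si](C)(C)C(C)(C)C | intermediate
15 | isopropenylmagnesium bromide | C=C(C)[Mg]Br | starting material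
16 | rac-(6Z)-12-(TBS-oxy)-2-methyl-6-[(PMB-oxy)methyl]dodeca-1,6-dien-10-yn-3-ol | C=C(C)C(O)CC/C(COCc1ccc(OC)cc1)=C/CCC#CCO[Si](C)(C)C(C)(C)C | intermediate
17 | 1-ethoxyvinyl ether of 16 (mixed ketene acetal) | C=C(OCC)OC(CC/C(COCc1ccc(OC)cc1)=C/CCC#CCO[Si](C)(C)C(C)(C)C)C(C)=C | intermediate
18 | ethyl (4E,8Z)-14-(TBS-oxy)-4-methyl-8-[(PMB-oxy)methyl]tetradeca-4,8-dien-12-ynoate | CCOC(=O)CC/C(C)=C/CC/C(COCc1ccc(OC)cc1)=C/CCC#CCO[Si](C)(C)C(C)(C)C | intermediate
19 | (4E,8Z)-14-(TBS-oxy)-4-methyl-8-[(PMB-oxy)methyl]tetradeca-4,8-dien-12-ynal | O=CCC/C(C)=C/CC/C(COCc1ccc(OC)cc1)=C/CCC#CCO[Si](C)(C)C(C)(C)C | intermediate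
20 | methyl acrylate | C=CC(=O)OC | starting material
21 | rac-methyl (6E,10Z)-16-(TBS-oxy)-3-hydroxy-6-methyl-2-methylidene-10-[(PMB-oxy)methyl]hexadeca-6,10-dien-14-ynoate | COC(=O)C(=C)C(O)CC/C(C)=C/CC/C(COCc1ccc(OC)cc1)=C/CCC#CCO[Si](C)(C)C(C)(C)C | intermediate
22 | methyl (2Z,6E,10Z)-2-(bromomethyl)-16-(TBS-oxy)-6-methyl-10-[(PMB-oxy)methyl]hexadeca-2,6,10-trien-14-ynoate | COC(=O)/C(CBr)=C/CC/C(C)=C/CC/C(COCc1ccc(OC)cc1)=C/CCC#CCO[Si](C)(C)C(C)(C)C | intermediate
23 | (2Z,6E,10Z)-2-(bromomethyl)-16-(TBS-oxy)-6-methyl-10-[(PMB-oxy)methyl]hexadeca-2,6,10-trien-14-yn-1-ol | OC/C(CBr)=C/CC/C(C)=C/CC/C(COCc1ccc(OC)cc1)=C/CCC#CCO[Si](C)(C)C(C)(C)C | intermediate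
24 | tert-butyl{[(6Z,10E,14Z)-16-bromo-11-methyl-7-[(PMB-oxy)methyl]-15-[(TIPS-oxy)methyl]hexadeca-6,10,14-trien-2-yn-1-yl]oxy}dimethylsilane | CC(C)[Si](OC/C(CBr)=C/CC/C(C)=C/CC/C(COCc1ccc(OC)cc1)=C/CCC#CCO[Si](C)(C)C(C)(C)C)(C(C)C)C(C)C | intermediate
25 | (6Z,10E,14Z)-16-bromo-11-methyl-7-[(PMB-oxy)methyl]-15-[(TIPS-oxy)methyl]hexadeca-6,10,14-trien-2-yn-1-ol | CC(C)[Si](OC/C(CBr)=C/CC/C(C)=C/CC/C(COCc1ccc(OC)cc1)=C/CCC#CCO)(C(C)C)C(C)C | intermediate
26 | (3E,7E,11Z)-11-[(PMB-oxy)methyl]-7-methyl-3-[(TIPS-oxy)methyl]-1-oxacycloheptadeca-3,7,11-trien-15-yne | O1CC#CCC/C=C(COCc2ccc(OC)cc2)/CC/C=C(C)/CC/C=C(CO[Si](C(C)C)(C(C)C)C(C)C)\C1 | intermediate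
27 | 17-lithio derivative of 26 (lithium on the propargylic O–CH carbon, C2) | [Li]C1OC/C(CO[Si](C(C)C)(C(C)C)C(C)C)=C\CC/C(C)=C/CC/C(COCc2ccc(OC)cc2)=C/CCC#C1 | intermediate
28 | (1R,6Z,10E,14S)-7-[(PMB-oxy)methyl]-11-methyl-14-[3-(TIPS-oxy)prop-1-en-2-yl]cyclotetradeca-6,10-dien-2-yn-1-ol | C=C(CO[Si](C(C)C)(C(C)C)C(C)C)[C@@H]1CC/C(C)=C/CC/C(COCc2ccc(OC)cc2)=C/CCC#C[C@@H]1O | intermediate
29 | sodium bis(2-methoxyethoxy)aluminate of 28 with Al bound to O(C2) and to C4 (five-membered oxa-aluminacycle) | C=C(CO[Si](C(C)C)(C(C)C)C(C)C)[C@@H]1CC/C(C)=C/CC/C(COCc2ccc(OC)cc2)=C/CC/C3=C/[C@@H]1O[Al-]3(OCCOC)OCCOC.[Na+] | intermediate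
30 | (1R,2Z,6Z,10E,14S)-3-iodo-7-[(PMB-oxy)methyl]-11-methyl-14-[3-(TIPS-oxy)prop-1-en-2-yl]cyclotetradeca-2,6,10-trien-1-ol | C=C(CO[Si](C(C)C)(C(C)C)C(C)C)[C@@H]1CC/C(C)=C/CC/C(COCc2ccc(OC)cc2)=C/CC/C(I)=C/[C@@H]1O | intermediate
31 | (1S,2E,6Z,10E,14S)-7-[(PMB-oxy)methyl]-3,11-dimethyl-14-[3-(TIPS-oxy)prop-1-en-2-yl]cyclotetradeca-2,6,10-trien-1-ol | C=C(CO[Si](C(C)C)(C(C)C)C(C)C)[C@@H]1CC/C(C)=C/CC/C(COCc2ccc(OC)cc2)=C/CC/C(C)=C/[C@@H]1O | intermediate
32 | (1S,2E,6Z,10E,14S)-14-(3-hydroxyprop-1-en-2-yl)-7-[(PMB-oxy)methyl]-3,11-dimethylcyclotetradeca-2,6,10-trien-1-ol | C=C(CO)[C@@H]1CC/C(C)=C/CC/C(COCc2ccc(OC)cc2)=C/CC/C(C)=C/[C@@H]1O | intermediate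
33 | 2-[(1S,2S,3E,7Z,11E)-2-hydroxy-8-[(PMB-oxy)methyl]-4,12-dimethylcyclotetradeca-3,7,11-trien-1-yl]prop-2-enal | C=C(C=O)[C@@H]1CC/C(C)=C/CC/C(COCc2ccc(OC)cc2)=C/CC/C(C)=C/[C@@H]1O | intermediate
34 | (1S,2S,3E,7Z,11E)-19-[(4-methoxybenzyl)oxy]cembra-3,7,11,15(17)-tetraene-16,2-lactol (both anomers at C16) | C=C1C(O)O[C@H]2/C=C(\C)CC/C=C(\COCc3ccc(OC)cc3)CC/C=C(\C)CC[C@@H]12 | intermediate
35 | (1S,2S,3E,7Z,11E)-19-[(4-methoxybenzyl)oxy]cembra-3,7,11,15(17)-tetraen-16,2-olide | C=C1C(=O)O[C@H]2/C=C(\C)CC/C=C(\COCc3ccc(OC)cc3)CC/C=C(\C)CC[C@@H]12 | intermediate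
36 | (1S,2S,3E,7Z,11E)-19-hydroxycembra-3,7,11,15(17)-tetraen-16,2-olide | C=C1C(=O)O[C@H]2/C=C(\C)CC/C=C(\CO)CC/C=C(\C)CC[C@@H]12 | intermediate
37 | (1S,2S,3E,7Z,11E)-19-acetoxycembra-3,7,11,15(17)-tetraen-16,2-olide = [(3aS,6E,10Z,14E,15aS)-6,14-dimethyl-3-methylidene-2-oxo-2,3,3a,4,5,8,9,12,13,15a-decahydrocyclotetradeca[b]furan-10-yl]methyl acetate | C=C1C(=O)O[C@H]2/C=C(\C)CC/C=C(\COC(C)=O)CC/C=C(\C)CC[C@@H]12 | target

**Step count and least certain steps**

Total: 22 steps. Longest linear sequence: 21 steps (steps 1, 2 and 4–22, from 1); step 3 is a one-step branch.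

Step 16 (key step). The most likely failure is poor discrimination between the two enantiotopic C2 protons, because a flexible 17-membered ether may bind the chiral lithium amide aggregate only loosely; a competing [1,2]-shift is a lesser risk. Fallback: from 26, run the ring contraction with achiral lithium 2,2,6,6-tetramethylpiperidide, which should give the same cis alcohol as a racemate, that is 28 together with its enantiomer F1. Esterification with (S)-2-methoxy-2-phenylacetic acid (DCC, DMAP) gives the diastereomeric esters, the (S)-2-methoxy-2-phenylacetate of 28, F2, and that of F1, F3. These are separated by chromatography, and methanolysis of F2 (K2CO3, MeOH) returns the route to 28.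

Step 15. The most likely failure is intermolecular O-alkylation (oligomers) outrunning the slow 17-membered closure, with SN2' attack at C1 as a second leak. Fallback (Nicholas etherification instead of Williamson), from 25: KOAc with 18-crown-6 in MeCN replaces bromide by acetate to give the allylic acetate F4, and K2CO3 in MeOH frees the diol F5. Co2(CO)8 then gives the hexacarbonyldicobalt complex F6. BF3·OEt2 at high dilution ionises the propargylic hydroxyl to the cobalt-stabilised cation, which the C17 hydroxyl captures to give the complexed cyclic ether F7; the bent complexed alkyne brings the chain ends together. Fe(NO3)3·9H2O in ethanol removes the metal and returns the route to 26.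

Step 17. The most likely failure is incomplete or misdirected hydroalumination inside the ring, because the O–Al unit must reach across an endocyclic triple bond, and protonolysis of the C–Al bond before iodination. Fallback, from 28: trans-hydrosilylation with BnMe2SiH and [Cp*Ru(MeCN)3]PF6, which for propargylic alcohols places silicon on the carbon distal to oxygen, gives the vinylsilane F8. Iododesilylation with N-iodosuccinimide in MeCN, with retention, returns the route to 30.

Step 10. The most likely failure is a slow, incomplete reaction, with aldol self-condensation of the enolisable aldehyde during the long exposure to amine. Fallback, from 19: 1,4-hydroalumination of methyl propiolate with i-Bu2AlH and N-methylmorpholine N-oxide gives the vinylalane F9, which adds to 19 at 0 °C and returns the route to 21 without an amine catalyst.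

**Further compounds**

F1 | step 16 | (1S,6Z,10E,14R)-7-[(PMB-oxy)methyl]-11-methyl-14-[3-(TIPS-oxy)prop-1-en-2-yl]cyclotetradeca-6,10-dien-2-yn-1-ol (enantiomer of 28) | C=C(CO[Si](C(C)C)(C(C)C)C(C)C)[C@H]1CC/C(C)=C/CC/C(COCc2ccc(OC)cc2)=C/CCC#C[C@H]1O
F2 | step 16 | (S)-2-methoxy-2-phenylacetate of 28 | C=C(CO[Si](C(C)C)(C(C)C)C(C)C)[C@@H]1CC/C(C)=C/CC/C(COCc2ccc(OC)cc2)=C/CCC#C[C@@H]1OC(=O)[C@@H](OC)c1ccccc1
F3 | step 16 | (S)-2-methoxy-2-phenylacetate of F1 | C=C(CO[Si](C(C)C)(C(C)C)C(C)C)[C@H]1CC/C(C)=C/CC/C(COCc2ccc(OC)cc2)=C/CCC#C[C@H]1OC(=O)[C@@H](OC)c1ccccc1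
F4 | step 15 | (2E,6E,10Z)-16-hydroxy-6-methyl-10-[(PMB-oxy)methyl]-2-[(TIPS-oxy)methyl]hexadeca-2,6,10-trien-14-yn-1-yl acetate | CC(C)[Si](OC/C(COC(C)=O)=C/CC/C(C)=C/CC/C(COCc1ccc(OC)cc1)=C/CCC#CCO)(C(C)C)C(C)C
F5 | step 15 | (2E,6E,10Z)-6-methyl-10-[(PMB-oxy)methyl]-2-[(TIPS-oxy)methyl]hexadeca-2,6,10-trien-14-yne-1,16-diol | CC(C)[Si](OC/C(CO)=C/CC/C(C)=C/CC/C(COCc1ccc(OC)cc1)=C/CCC#CCO)(C(C)C)C(C)C
F6 | step 15 | hexacarbonyldicobalt complex, Co2(CO)6, of the triple bond of F5 | CC(C)[Si](OC/C(CO)=C/CC/C(C)=C/CC/C(COCc1ccc(OC)cc1)=C/CCC12[Co]3(=C=O)(=C=O)(=C=O)[Co]1(=C=O)(=C=O)(=C=O)C23CO)(C(C)C)C(C)C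
F7 | step 15 | hexacarbonyldicobalt complex, Co2(CO)6, of the triple bond of 26 | O1CC23[Co]4(=C=O)(=C=O)(=C=O)[Co]2(=C=O)(=C=O)(=C=O)C34CC/C=C(COCc5ccc(OC)cc5)/CC/C=C(C)/CC/C=C(CO[Si](C(C)C)(C(C)C)C(C)C)\C1
F8 | step 17 | (1R,2Z,6Z,10E,14S)-3-[benzyl(dimethyl)silyl]-7-[(PMB-oxy)methyl]-11-methyl-14-[3-(TIPS-oxy)prop-1-en-2-yl]cyclotetradeca-2,6,10-trien-1-ol | C=C(CO[Si](C(C)C)(C(C)C)C(C)C)[C@@H]1CC/C(C)=C/CC/C(COCc2ccc(OC)cc2)=C/CC/C([Si](C)(C)Cc2ccccc2)=C/[C@@H]1O
F9 | step 10 | methyl 2-[bis(2-methylpropyl)alumanyl]prop-2-enoate | C=C([Al](CC(C)C)CC(C)C)C(=O)OC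
A1 | alternative 1 | methyl (2Z,6E,10Z,14E)-10-(acetoxymethyl)-2-(bromomethyl)-6,14-dimethyl-16-oxohexadeca-2,6,10,14-tetraenoate | COC(=O)/C(CBr)=C/CC/C(C)=C/CC/C(COC(C)=O)=C/CC/C(C)=C/C=O
A2 | alternative 2 | 1,3-dioxoisoindolin-2-yl (4E,8Z,12E)-8-(acetoxymethyl)-4,12-dimethyl-13-[(2S)-5-oxo-4-(phenylsulfonylmethyl)-2,5-dihydrofuran-2-yl]trideca-4,8,12-trienoate | O=C1O[C@@H](/C=C(\C)CC/C=C(\COC(C)=O)CC/C=C(\C)CCC(=O)ON2C(=O)c3ccccc3C2=O)C=C1CS(=O)(=O)c1ccccc1
A3 | alternative 3 | 18-membered macrolactone: the C17 hydroxymethyl group of the (2S)-butenolide esterified by the carboxyl carbon attached to C14 | O=C1OCC2=C[C@@H](OC2=O)/C=C(\C)CC/C=C(\COC(C)=O)CC/C=C(\C)CC1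
A4 | alternative 3 | 14-carboxy derivative of 37 (configuration at C14 open) | C=C1C(=O)O[C@H]2/C=C(\C)CC/C=C(\COC(C)=O)CC/C=C(\C)CC(C(=O)O)[C@@H]12
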